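**Retrosynthetic overview**
1. Target triacid 21 ⇐ trimethyl ester 20. Ring D is closed last: C13–C16 by Nozaki–Hiyama–Kishi closure of bromoallyl ketone 19, and C8–C15 by Hosomi–Sakurai addition to tricyclic enone 17.
2. Ring B: C6–C8 by intramolecular ester-enolate addition to the vinylogous ester carbonyl of 15, followed by enol-ether transposition to enone 17.
3. Key bond C9–C10 (joins rings A and C, creates the C10 quaternary centre): oxidative heterocoupling of the C10 ester enolate of 10 with the α′-enolate of 3-ethoxycyclohexenone 11. Both carbons are natural donor sites; one-electron oxidation turns C10 into an enolonium-type acceptor (1,4-relationship C8=O/C20).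
4. Ring A: Diels–Alder reaction of 1 with 2, then an alkaloid-mediated kinetic resolution that fixes C5. C4 (methylation) and C10 (key step) are both set trans to the C5 carboxyl arm; Arndt–Eistert homologation supplies C6.
5. Ring order: A → A joined to C → B → D.

Assumption and convention: quinidine is taken as the cinchona pseudo-enantiomer matched to the enantiomer of 3 that is drawn (if the opposite sense is found, quinine is used and nothing else changes); gibberellane numbering is used for all intermediates (C7, C19, C20 = carboxyl carbons on C6, C4, C10), and α/β follow the customary gibberellin drawing (C19 and C20 α; H5, H9 and the C7 carboxyl β).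

**Step 1**
Reactants: 1 maleic anhydride; 2 methyl (2E)-penta-2,4-dienoate
Product: 3 racemic endo adduct methyl 1,3-dioxo-1,3,3a,4,7,7a-hexahydro-2-benzofuran-4-carboxylate
Conditions: PhMe, BHT (cat.), 100 °C
Reagents that add atoms: none
Why: Thermal Diels–Alder reaction whose endo transition state puts the diene ester and the anhydride on one face (all-cis), which ties the C5 configuration to the position of the C2=C3 double bond, while C4–H and C10–H are re-set later by enolate chemistry.

**Step 2**
Reactants: 3 racemic endo adduct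
Product: 4 all-cis-2,6-bis(methoxycarbonyl)cyclohex-3-ene-1-carboxylic acid
Conditions: quinidine (1.0 equiv), MeOH (0.55 equiv), PhMe, −55 °C; aq. NaHCO3 extraction, then acidify
Reagents that add atoms: methanol (CO)
Why: Cinchona-alkaloid-mediated anhydride methanolysis run as a kinetic resolution, in which only the enantiomer whose less hindered C20 carbonyl (remote from the C4 ester) is alkaloid-matched is opened quickly, so that half-ester 4 (at most 50 %) is separated from unreacted ent-3 by base extraction and the absolute configuration (C5) is fixed here.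

**Step 3**
Reactants: 4 all-cis half-ester
Product: 6 2,6-bis(methoxycarbonyl)-2-methylcyclohex-3-ene-1-carboxylic acid, via dilithium dienolate 5 (not isolated)
Conditions: LiN(iPr)2 (2.1 equiv), THF–DMPU, −78 to −40 °C; MeI, −78 °C; aq. HCl
Reagents that add atoms: iodomethane (CI)
Why: Dianion alkylation in which the second equivalent of base removes the allylic C4–H (more acidic than C10–H) and the lithium dienolate is methylated at its α-carbon on the face anti to the vicinal C5 carboxylate, setting the C4 quaternary centre (methyl β, C19 ester α).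

**Step 4**
Reactants: 6 C4-methylated cyclohexene acid
Product: 7 2,6-bis(methoxycarbonyl)-2-methylcyclohexane-1-carboxylic acid
Conditions: H2 (1 atm), Pd/C, EtOAc, 23 °C
Reagents that add atoms: none
Why: Heterogeneous catalytic hydrogenation removes the C2=C3 double bond, whose only role was to direct the enolisation of step 3, without touching a stereocentre.

**Step 5**
Reactants: 7 saturated diester acid
Product: 10 2-[2,6-bis(methoxycarbonyl)-2-methylcyclohexyl]acetic acid, via acid chloride 8 (not isolated), via diazoketone 9 (not isolated)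
Conditions: (COCl)2, DMF (cat.), CH2Cl2, 0–23 °C; CH2N2, Et2O, 0 °C; PhCO2Ag (0.1 equiv), Et3N, THF–H2O, 23 °C
Reagents that add atoms: diazomethane (C=[N+]=[N-]); water (O)
Why: Arndt–Eistert homologation, in which the Wolff rearrangement migrates C5 with retention and turns the C5 carboxyl into the C6–C7 acetic acid arm.

**Step 6 (key step)**
Reactants: 10 ring A acetic acid diester; 11 3-ethoxycyclohex-2-en-1-one
Product: 15 dimethyl 3-(4-ethoxy-2-oxocyclohex-3-en-1-yl)-2-(2-methoxy-2-oxoethyl)-1-methylcyclohexane-1,3-dicarboxylate, via dilithium dianion 12 (not isolated), via lithium enolate 13 (not isolated), via coupled acid 14 (not isolated)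
Conditions: 11 (2 equiv), LiN(iPr)2 (4.2 equiv), THF, −78 °C; Fe(acac)3 (3.3 equiv), −78 to 23 °C; cold aq. HCl to pH 4; then TMSCHN2, PhMe–MeOH, 0 °C
Reagents that add atoms: trimethylsilyldiazomethane (C[Si](C)(C)C=[N+]=[N-])
Why: Proposed new method: trivalent iron oxidises the more easily oxidised, fully substituted ester enolate of 12 to a tertiary α-ester radical (a one-electron enolonium equivalent at C10) that is captured at C9 by the excess enolate 13, and a second equivalent of iron oxidises the resulting ketyl radical anion, so that two natural donor carbons are joined; the closest known reaction type is the iron- or copper-mediated oxidative heterocoupling of two different lithium enolates, which has not been shown to build a quaternary centre from a carboxylate-bearing dianion; the new bond at C10 forms anti to the vicinal C5 arm and anti to the axial C19 ester (C9 β, C20 α), and C9 arises as an epimer mixture that is corrected in step 7.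

**Step 7**
Reactants: 15 coupled triester
Product: 17 trimethyl 1-methyl-7-oxo-2,3,4,4a,4b,5,6,7,9,9a-decahydro-1H-fluorene-1,4a,9-tricarboxylate, via tertiary alcohol 16 (not isolated)
Conditions: LiN(SiMe3)2 (1.2 equiv), THF, −78 to −20 °C; 1 M HCl, THF, 23 °C; then DBU (0.3 equiv), PhMe, 60 °C
Reagents that add atoms: water (O)
Why: Intramolecular Stork–Danheiser sequence in which the C6 ester enolate adds 5-exo to the vinylogous-ester carbonyl C8, acid transposes the enol ether into the C13 enone, and catalytic DBU equilibrates the γ-centre C9 and the α-centre C6 to the expected more stable isomer (ring C syn to the C20 ester and anti to ring A, C7 ester trans to C4).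

**Step 8**
Reactants: 17 tricyclic enone; 18 (2-bromoprop-2-en-1-yl)trimethylsilane
Product: 19 trimethyl 8a-(2-bromoprop-2-en-1-yl)-1-methyl-7-oxododecahydro-1H-fluorene-1,4a,9-tricarboxylate
Conditions: TiCl4 (1.5 equiv), CH2Cl2, −78 °C
Reagents that add atoms: none
Why: Hosomi–Sakurai conjugate allylation in which the allylsilane attacks C8 of the TiCl4-activated enone trans to the C9–C10 bond (syn to H9), as fused bicyclic enones give the cis-fused ketone, setting the C8 quaternary centre with C15 β.

**Step 9**
Reactants: 19 bromoallyl ketone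
Product: 20 trimethyl ent-13-hydroxygibberell-16-ene-7,19,20-trioate
Conditions: CrCl2 (6 equiv), NiCl2 (5 mol %), DMF, 23–50 °C; aq. NH4Cl
Reagents that add atoms: none
Why: Intramolecular Nozaki–Hiyama–Kishi reaction in which the alkenylchromium centre at C16 adds to the C13 ketone, and the one-carbon C15 tether allows only the bicyclo[3.2.1]octane geometry, so C13 is set by C8 and the 16-methylene is retained.

**Step 10**
Reactants: 20 trimethyl ent-13-hydroxygibberell-16-ene-7,19,20-trioate
Product: 21 ent-13-hydroxygibberell-16-ene-7,19,20-trioic acid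
Conditions: LiSPr (10 equiv), HMPA, 50 °C; aq. HCl to pH 3, 0 °C
Reagents that add atoms: none
Why: SN2 demethylation of the three methyl esters by thiolate at O–CH3, which is insensitive to the hindrance at C4 and C10 and spares the tertiary allylic alcohol, the exocyclic alkene and all stereocentres.

**Compound list**
1 | maleic anhydride | O=C1OC(=O)C=C1 | starting material
2 | methyl (2E)-penta-2,4-dienoate | COC(=O)/C=C/C=C | starting material
3 | methyl 1,3-dioxo-1,3,3a,4,7,7a-hexahydro-2-benzofuran-4-carboxylate, endo all-cis adduct, racemic (the enantiomer carried on is drawn) | [C@H]1(C(=O)O2)CC=C[C@@H](C(=O)OC)[C@H]1C2=O | intermediate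
4 | all-cis-2,6-bis(methoxycarbonyl)cyclohex-3-ene-1-carboxylic acid, single enantiomer (C5 acid, C4 and C10 esters, all α) | [C@H]1(C(=O)OC)CC=C[C@@H](C(=O)OC)[C@H]1C(=O)O | intermediate
5 | dilithium salt of 4 (C5 carboxylate, C4 ester dienolate) | [C@H]1(C(=O)OC)CC=CC(=C([O-])OC)[C@H]1C(=O)[O-].[Li+].[Li+] | intermediate
6 | 2,6-bis(methoxycarbonyl)-2-methylcyclohex-3-ene-1-carboxylic acid (C4 methyl β, trans to the C5 carboxyl) | [C@H]1(C(=O)OC)CC=C[C@@](C)(C(=O)OC)[C@H]1C(=O)O | intermediate
7 | 2,6-bis(methoxycarbonyl)-2-methylcyclohexane-1-carboxylic acid (same configuration as 6) | [C@H]1(C(=O)OC)CCC[C@@](C)(C(=O)OC)[C@H]1C(=O)O | intermediate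
8 | acid chloride of 7 | [C@H]1(C(=O)OC)CCC[C@@](C)(C(=O)OC)[C@H]1C(=O)Cl | intermediate
9 | diazoketone from 8 | [C@H]1(C(=O)OC)CCC[C@@](C)(C(=O)OC)[C@H]1C(=O)C=[N+]=[N-] | intermediate
10 | 2-[2,6-bis(methoxycarbonyl)-2-methylcyclohexyl]acetic acid (acetic acid arm α, cis to both esters) | [C@H]1(C(=O)OC)CCC[C@@](C)(C(=O)OC)[C@H]1CC(=O)O | intermediate
11 | 3-ethoxycyclohex-2-en-1-one | CCOC1=CC(=O)CCC1 | starting material
12 | dilithium salt of 10 (C7 carboxylate, C10 ester enolate) | COC([O-])=C1CCC[C@@](C)(C(=O)OC)[C@H]1CC(=O)[O-].[Li+].[Li+] | intermediate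
13 | lithium 3-ethoxycyclohexa-2,6-dien-1-olate (α′-enolate of 11) | CCOC1=CC([O-])=CCC1.[Li+] | intermediate
14 | 2-[3-(4-ethoxy-2-oxocyclohex-3-en-1-yl)-2,6-bis(methoxycarbonyl)-2-methylcyclohexyl]acetic acid (C10: C9 β, C20 α; C9 epimer mixture) | CCOC1=CC(=O)C(CC1)[C@]2(C(=O)OC)CCC[C@@](C)(C(=O)OC)[C@H]2CC(=O)O | intermediate
15 | dimethyl 3-(4-ethoxy-2-oxocyclohex-3-en-1-yl)-2-(2-methoxy-2-oxoethyl)-1-methylcyclohexane-1,3-dicarboxylate (methyl ester of 14; C9 epimer mixture) | CCOC1=CC(=O)C(CC1)[C@]2(C(=O)OC)CCC[C@@](C)(C(=O)OC)[C@H]2CC(=O)OC | intermediate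
16 | ring B aldol adduct: C8 tertiary alcohol with C13 ethyl enol ether (C6, C8, C9 mixtures) | CCOC=1CCC2[C@]3(C(=O)OC)CCC[C@@](C)(C(=O)OC)[C@H]3C(C(=O)OC)C2(O)C=1 | intermediate
17 | trimethyl 1-methyl-7-oxo-2,3,4,4a,4b,5,6,7,9,9a-decahydro-1H-fluorene-1,4a,9-tricarboxylate (rings A, B, C; C8=C14 enone; H5 β, H9 β, C7 ester β, C19 and C20 esters α) | O=C1CC[C@H]2[C@]3(C(=O)OC)CCC[C@@](C)(C(=O)OC)[C@H]3[C@H](C(=O)OC)C2=C1 | intermediate
18 | (2-bromoprop-2-en-1-yl)trimethylsilane | C=C(Br)C[Si](C)(C)C | starting material
19 | trimethyl 8a-(2-bromoprop-2-en-1-yl)-1-methyl-7-oxododecahydro-1H-fluorene-1,4a,9-tricarboxylate (C15 β, rings B and C cis-fused) | C=C(Br)C[C@]12CC(=O)CC[C@H]1[C@]1(C(=O)OC)CCC[C@@](C)(C(=O)OC)[C@H]1[C@@H]2C(=O)OC | intermediate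
20 | trimethyl ent-13-hydroxygibberell-16-ene-7,19,20-trioate (trimethyl ester of the target) | C=C1C[C@]23C[C@@]1(O)CC[C@H]2[C@]1(C(=O)OC)CCC[C@@](C)(C(=O)OC)[C@H]1[C@@H]3C(=O)OC | intermediate
21 | ent-13-hydroxygibberell-16-ene-7,19,20-trioic acid (the target gibberellin) | C=C1C[C@]23C[C@@]1(O)CC[C@H]2[C@]1(C(=O)O)CCC[C@@](C)(C(=O)O)[C@H]1[C@@H]3C(=O)O | target

**Totals**
Total step count: 10. Longest linear sequence: 10 steps (1 and 2 to 21); 11 and 18 are bought.

**The three steps most likely to fail**

Step 6. The coupling must form a quaternary centre between two hindered partners, and homocoupling of enolate 13 competes. The fallback replaces the one-pot radical coupling by a two-stage polar enolonium coupling and sets out from 10 and 11. Ketone 11 is converted with LiN(iPr)2 and TMSCl into 1-ethoxy-3-(trimethylsilyloxy)cyclohexa-1,3-diene F1. Acid 10 is converted with LiN(iPr)2 (2.2 equiv) and TMSCl into the trimethylsilyl ester ketene silyl acetal F2. F1 is treated with PhI(OAc)2 and BF3·OEt2 at −78 °C to give the α′-[acetoxy(phenyl)iodanyl] ketone F3, a preformed enolonium of trivalent iodine. F2 then attacks C9 of this species in a Mukaiyama-type substitution to give the coupled trimethylsilyl ester F4. Aqueous work-up cleaves the silyl ester and brings the route back at acid 14.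

Step 7. The base must enolise the C6 arm rather than ring C, the enone must not slip out of conjugation into the C6=C8 unsaturated ester, and the route relies on the natural C9 configuration being the thermodynamic one in enone 17. The fallback reverses the order of the two additions to C8 and sets out from 15. Barbier addition of (2-bromoallyl)zinc bromide (2,3-dibromopropene, Zn, THF) to the C8 carbonyl gives dimethyl 3-[2-(2-bromoprop-2-en-1-yl)-4-ethoxy-2-hydroxycyclohex-3-en-1-yl]-2-(2-methoxy-2-oxoethyl)-1-methylcyclohexane-1,3-dicarboxylate F5. Brief treatment with 1 M HCl transposes it to dimethyl 3-[2-(2-bromoprop-2-en-1-yl)-4-oxocyclohex-2-en-1-yl]-2-(2-methoxy-2-oxoethyl)-1-methylcyclohexane-1,3-dicarboxylate F6. NaOMe in MeOH then equilibrates C9 through the dienolate while the C6 ester enolate closes ring B by a reversible intramolecular Michael addition onto C8. This gives the cis-fused ketone under thermodynamic control and comes back to the route at 19, so step 8 is not needed.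

Step 8. C8 is flanked by C6 and C9 and the bromine-bearing allylsilane is a weak nucleophile, so conjugate addition may be slow or may give 1,2-addition. The fallback sets out from 17. TiCl4-promoted conjugate propargylation with the smaller, more reactive allenyltributylstannane gives trimethyl 1-methyl-7-oxo-8a-(prop-2-yn-1-yl)dodecahydro-1H-fluorene-1,4a,9-tricarboxylate F7. Reductive ketyl–alkyne cyclisation (SmI2, HMPA, t-BuOH, THF, 0 °C) then joins C13 to C16 in a 5-exo-dig closure, leaves the exocyclic methylene and the tertiary alcohol, and comes back to the route at 20, so step 9 is not needed.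

**Further compounds**
F1 | step 6 | 1-ethoxy-3-(trimethylsilyloxy)cyclohexa-1,3-diene | CCOC1=CC(O[Si](C)(C)C)=CCC1
F2 | step 6 | trimethylsilyl ester ketene silyl acetal of 10 | COC(O[Si](C)(C)C)=C1CCC[C@@](C)(C(=O)OC)[C@H]1CC(=O)O[Si](C)(C)C
F3 | step 6 | 6-[acetoxy(phenyl)iodanyl]-3-ethoxycyclohex-2-en-1-one | CCOC1=CC(=O)C(CC1)I(OC(C)=O)c1ccccc1
F4 | step 6 | trimethylsilyl ester of 14 | CCOC1=CC(=O)C(CC1)[C@]2(C(=O)OC)CCC[C@@](C)(C(=O)OC)[C@H]2CC(=O)O[Si](C)(C)C
F5 | step 7 | dimethyl 3-[2-(2-bromoprop-2-en-1-yl)-4-ethoxy-2-hydroxycyclohex-3-en-1-yl]-2-(2-methoxy-2-oxoethyl)-1-methylcyclohexane-1,3-dicarboxylate | C=C(Br)CC1(O)C=C(OCC)CCC1[C@]2(C(=O)OC)CCC[C@@](C)(C(=O)OC)[C@H]2CC(=O)OC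
F6 | step 7 | dimethyl 3-[2-(2-bromoprop-2-en-1-yl)-4-oxocyclohex-2-en-1-yl]-2-(2-methoxy-2-oxoethyl)-1-methylcyclohexane-1,3-dicarboxylate | C=C(Br)CC1=CC(=O)CCC1[C@]2(C(=O)OC)CCC[C@@](C)(C(=O)OC)[C@H]2CC(=O)OC
F7 | step 8 | trimethyl 1-methyl-7-oxo-8a-(prop-2-yn-1-yl)dodecahydro-1H-fluorene-1,4a,9-tricarboxylate | C#CC[C@]12CC(=O)CC[C@H]1[C@]1(C(=O)OC)CCC[C@@](C)(C(=O)OC)[C@H]1[C@@H]2C(=O)OC
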